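You ask which species leads at the end of Monday's and Thursday's flasks, and how much of it there is. Your hunch is that Thursday's cold flask still holds mostly substrate. I read it otherwise.

| flask | substrate | coupling partner | temperature | remark | time |
|---|---|---|---|---|---|
| cedar | 0.025 M | 0.95 equiv | −15 °C | run made earlier |  |
| oak | 0.10 M | 0.95 equiv | −4 °C | run made earlier |  |
| Monday's | 0.050 M | 0.950 equiv | 0 °C |  | 5.0 min |
| Thursday's | 0.050 M | 0.950 equiv | −20 °C |  | 5.0 min |

cedar run (percent of the substrate charged)

| time / min | isomer of the product / % | target / % | substrate / % | intermediate / % |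
|---|---|---|---|---|
| 0.250 | 2.2 | 3.4 | 87.7 | 7.6 |
| 0.333 | 1.7 | 3.4 | 85.8 | 7.9 |
| 0.500 | 4.9 | 5.9 | 79.7 | 9.6 |
| 0.833 | 4.5 | 13.6 | 69.1 | 10.9 |
| 1.33 | 8.8 | 20.8 | 58.7 | 10.9 |
| 2.00 | 8.9 | 31.2 | 50.1 | 8.5 |
| 3.00 | 9.5 | 43.5 | 38.7 | 9.6 |

oak run (percent of the substrate charged)

| time / s | isomer of the product / % | target / % | substrate / % | intermediate / % |
|---|---|---|---|---|
| 12.0 | 5.9 | 17.0 | 49.0 | 30.1 |
| 25.0 | 5.4 | 24.7 | 31.4 | 33.4 |
| 40.0 | 6.8 | 36.8 | 23.1 | 34.4 |
| 50.0 | 6.9 | 39.7 | 20.7 | 32.4 |
| 60.0 | 6.3 | 46.4 | 19.0 | 26.4 |
| 80.0 | 6.7 | 54.2 | 15.6 | 26.2 |

(readings scatter by 1 percentage point)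

* which of these there is most of at the end, counted by the substrate in it, Monday's (intermediate / isomer of the product / substrate / target)
* which of these there is most of at the end, counted by the substrate in it, Thursday's (intermediate / isomer of the product / substrate / target)
* amount of the one of these that there is most of at the end, in percent of the substrate charged, Monday's
* amount of the one of these that there is most of at the end, in percent of the substrate charged, Thursday's

- a reading or a percentage of target counts all its forms, free or not

I take substrate and coupling partner to react one to one, with the partner as limiting reagent. I solve substrate left at both ends. Here substrate left is a fraction of its charge, and the clock is rate constant times starting [substrate] times time. Late on it tends to the gap between the charges, 0.0500. Early on it falls as 1 − (1 − gap)·clock. Second-order kinetics joins the two ends: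

left = gap / (1 − (1 − gap)·exp(−gap·clock))

Solved for the clock, the last reading of each run gives a rate constant:

cedar run, −15 °C: k = 0.387 /M/s
oak run, −4 °C: k = 0.838 /M/s

I draw ln k straight against temperature through these two readings:

Thursday's, −20 °C: k = 0.272 /M/s
Monday's, 0 °C: k = 1.11 /M/s

Thursday's clock reads 4.08, the clock being rate constant times starting [substrate] times time. Monday's reads 16.6.

Thursday's substrate left: 22.2 %
Monday's substrate left: 8.52 %

The cedar run's last reading has 71.0 % of reacted substrate as target. Applied to Thursday's flask, that gives target 55.2 %, more than substrate. On Monday's flask I commit to target leading, below the 91.5 % that has reacted.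

The forecast also names target for both flasks, 80 % on Monday's and 47 % on Thursday's, and says of the slowing intermediate-to-target conversion, “This looks like target inhibition”.

Monday's flask gives target at 83.6 %. Thursday's flask gives target at 56.4 %, with substrate at 25.9 %.

    substrate + coupling partner → intermediate + by-product (k = 0.230 /M/s, Ea = 50.0 kJ/mol)
    intermediate ⇌ target (K = 2.20, k = 0.0260 /s, Ea = 59.0 kJ/mol, ΔH = −55.0 kJ/mol)
    intermediate ⇌ isomer of the product (K = 2.30, k = 0.00890 /s, Ea = 63.0 kJ/mol, ΔH = −83.0 kJ/mol)
    crystals ⇌ target, rate k4*(cs4 - [target]) while solid is left; crystals form when [target] > cs4 (solubility = 0.570 mM, k = 0.0530 /s)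
    coupling partner + target ⇌ idle adduct, settled at all times (K = 26.0 /M, ΔH = −68.0 kJ/mol)
    (constants at −20 °C)

In Thursday's flask, substrate keeps feeding intermediate late in the run, falling from 40.3 % at 2.50 min to 25.9 % at 5.00 min, while intermediate and free dissolved target relax toward each other by that step with a half-life of 0.305 min, shorter than the run. Over that same stretch in Thursday's flask, crystals, counted in target, grow from 31.0 % to 52.7 %, and intermediate ends at 4.61 %. The same flask with 0.020 M of substrate has a clock of 1.63, which gives 40.2 % left. It holds 44.7 % substrate, more than its target of 38.9 %.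

(The data come from a simulation for substances that don't exist, and the scatter is random.)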